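The route rests on cutting the dihydrofuran ring of the B-ring unit between its CH2 carbon (C-3) and the arene carbon C-3a, the carbon flanked by the phenol carbon and the ring-oxygen carbon. The key step, a Pd(0)-catalysed intramolecular C(sp3)–H arylation, turns the methyl group of a lactate-derived (S)-aryl ether into that CH2 and closes the five-membered ring in one operation, with the stereocentre already in place. Its precursor is a 2-bromoresorcinol ether: bromine on the flanked carbon, a MOM ether on one side and the O–CH(CH3)–C(CH3)2OSiEt3 chain on the other. Directed borylation, Suzuki coupling with a 6-prenyl-3-iodochromone and acid deprotection finish the synthesis.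

Key step: step 5

Remark: tert-butyl 2-methylbut-3-en-2-yl carbonate (13) is taken as purchasable; otherwise it is made from 2-methylbut-3-en-2-ol and Boc2O.

Step 1
Reactants: 1 2-bromoresorcinol
Product: 2 2-bromo-3-(methoxymethoxy)phenol
Conditions: MOMCl (1.0 equiv), iPr2NEt, CH2Cl2, 0 °C to rt
Reagents that add atoms: chloromethyl methyl ether (MOMCl), COCCl
Why: O-alkylation of a phenol with an α-chloro ether; the two hydroxyl groups of 1 are equivalent, so one equivalent of MOMCl should give mainly the mono-ether beside recoverable 1 and separable bis-ether.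

Step 2
Reactants: 2 2-bromo-3-(methoxymethoxy)phenol; 3 ethyl (R)-lactate
Product: 4 ethyl (2S)-2-[2-bromo-3-(methoxymethoxy)phenoxy]propanoate
Conditions: PPh3, DIAD, THF, 0 °C to rt
Reagents that add atoms: none
Why: Mitsunobu reaction, in which the phenol displaces the activated secondary hydroxyl of the lactate by SN2 with inversion, so that (R)-lactate sets the (S) configuration of the ether carbon.

Step 3
Reactants: 4 ethyl (2S)-2-[2-bromo-3-(methoxymethoxy)phenoxy]propanoate
Product: 6 (3S)-3-[2-bromo-3-(methoxymethoxy)phenoxy]-2-methylbutan-2-ol, via methyl ketone 5 (not isolated)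
Conditions: MeMgBr (3 equiv), THF, −78 to 0 °C; aq. NH4Cl
Reagents that add atoms: methylmagnesium bromide, C[Mg]Br
Why: Double Grignard addition to the ester through the methyl ketone, with the aryl bromide and the MOM ether inert at low temperature and the stereocentre untouched because addition should outrun enolisation.

Step 4
Reactants: 6 (3S)-3-[2-bromo-3-(methoxymethoxy)phenoxy]-2-methylbutan-2-ol
Product: 7 {[(3S)-3-[2-bromo-3-(methoxymethoxy)phenoxy]-2-methylbutan-2-yl]oxy}triethylsilane
Conditions: Et3SiCl, imidazole, DMAP (cat.), DMF, rt to 40 °C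
Reagents that add atoms: chlorotriethylsilane, CC[Si](Cl)(CC)CC
Why: Imidazole-promoted silylation of the tertiary alcohol, which masks the hydroxyl so that neither Pd-alkoxide C–O coupling in step 5 nor alkoxide-directed lithiation in step 6 can interfere.

Step 5
Reactants: 7 {[(3S)-3-[2-bromo-3-(methoxymethoxy)phenoxy]-2-methylbutan-2-yl]oxy}triethylsilane
Product: 8 triethyl({2-[(2S)-4-(methoxymethoxy)-2,3-dihydro-1-benzofuran-2-yl]propan-2-yl}oxy)silane
Conditions: Pd(OAc)2 (5 mol %), PCy3·HBF4 (10 mol %), PivOH (30 mol %), Cs2CO3, mesitylene, 140 °C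
Reagents that add atoms: none
Why: Oxidative addition of Pd(0)/PCy3 into the C–Br bond, exchange of bromide for pivalate, concerted metalation–deprotonation of a C–H bond of the methyl group on the ether carbon and C(sp2)–C(sp3) reductive elimination should form the aryl–CH2 bond. The closest known reaction type is the Pd(0)/pivalate-catalysed intramolecular C(sp3)–H arylation of 2-bromoaryl alkyl ethers to 2,3-dihydrobenzofurans. The five-membered O-heterocycle is closed by reductive elimination from a six-membered oxapalladacycle (Pd, C-3a, C-7a, O, C-2, C-3). No new stereocentre is formed; the (S) centre set in step 2 has no bond broken and keeps its configuration. The step needs site selectivity for the primary C–H bonds of the methyl group on the ether carbon over those of the gem-dimethyl, MOM and SiEt3 groups, and only that methyl group can give a six-membered palladacycle (the gem-dimethyl groups would need a seven-membered one). The bromine fixes the ring fusion at the carbon between the two oxygen-bearing carbons, and the silyl ether excludes C–O coupling of the tertiary alcohol.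

Step 6
Reactants: 8 triethyl({2-[(2S)-4-(methoxymethoxy)-2,3-dihydro-1-benzofuran-2-yl]propan-2-yl}oxy)silane
Product: 10 2-[(2S)-4-(methoxymethoxy)-2-{2-[(triethylsilyl)oxy]propan-2-yl}-2,3-dihydro-1-benzofuran-5-yl]-4,4,5,5-tetramethyl-1,3,2-dioxaborolane, via aryllithium 9 (not isolated)
Conditions: s-BuLi, TMEDA, THF, −78 °C; then iPrOBpin, −78 °C to rt; aq. NH4Cl
Reagents that add atoms: 2-isopropoxy-4,4,5,5-tetramethyl-1,3,2-dioxaborolane (iPrOBpin), CC(C)OB1OC(C)(C)C(C)(C)O1
Why: Directed ortho-metalation, in which the OMOM group is a stronger director than the ring ether oxygen and has C-5 as its only free ortho position, followed by trapping of the aryllithium with the borate ester.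

Step 7
Reactants: 11 2,4,6-trihydroxyacetophenone
Product: 12 1-[2,6-dihydroxy-4-(methoxymethoxy)phenyl]ethanone
Conditions: MOMCl (1.05 equiv), iPr2NEt, CH2Cl2, 0 °C
Reagents that add atoms: chloromethyl methyl ether (MOMCl), COCCl
Why: Phenol O-alkylation that should be selective for the 4-OH, the most acidic hydroxyl and the only one not hydrogen-bonded to the acetyl group.

Step 8
Reactants: 12 1-[2,6-dihydroxy-4-(methoxymethoxy)phenyl]ethanone; 13 tert-butyl 2-methylbut-3-en-2-yl carbonate
Product: 14 1-[2-hydroxy-4-(methoxymethoxy)-6-(2-methylbut-3-en-2-yloxy)phenyl]ethanone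
Conditions: Pd(PPh3)4 (3 mol %), 4 Å MS, THF, 0 °C to rt
Reagents that add atoms: none
Why: Tsuji–Trost O-allylation, in which the phenoxide attacks the more substituted terminus of the 1,1-dimethyl-π-allyl palladium complex at low temperature to give the tertiary ether, the two hydroxyls of 12 being equivalent and the remaining hydrogen-bonded one reacting more slowly.

Step 9
Reactants: 14 1-[2-hydroxy-4-(methoxymethoxy)-6-(2-methylbut-3-en-2-yloxy)phenyl]ethanone
Product: 16 3-iodo-7-(methoxymethoxy)-5-(2-methylbut-3-en-2-yloxy)-4H-chromen-4-one, via enaminone 15 (not isolated)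
Conditions: Me2NCH(OMe)2, 60 °C; concentrate; then I2, pyridine, CHCl3, rt
Reagents that add atoms: N,N-dimethylformamide dimethyl acetal, COC(OC)N(C)C; iodine, II
Why: Enaminone condensation followed by iodine-induced cyclisation of the single free ortho-hydroxyl with loss of dimethylamine (3-iodochromone synthesis), run below the temperature of the Claisen rearrangement so that the ether still marks the future O-5 when the pyranone ring closes.

Step 10
Reactants: 16 3-iodo-7-(methoxymethoxy)-5-(2-methylbut-3-en-2-yloxy)-4H-chromen-4-one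
Product: 18 5-hydroxy-3-iodo-7-(methoxymethoxy)-6-(3-methylbut-2-en-1-yl)-4H-chromen-4-one, via dienone 17 (not isolated)
Conditions: toluene, 110 °C
Reagents that add atoms: none
Why: Aromatic Claisen rearrangement, in which O-5 has C-6 as its only free ortho position and the allylic inversion of the 1,1-dimethylallyl group delivers the linear prenyl group there before tautomerisation restores the hydrogen-bonded 5-OH.

Step 11
Reactants: 18 5-hydroxy-3-iodo-7-(methoxymethoxy)-6-(3-methylbut-2-en-1-yl)-4H-chromen-4-one; 10 2-[(2S)-4-(methoxymethoxy)-2-{2-[(triethylsilyl)oxy]propan-2-yl}-2,3-dihydro-1-benzofuran-5-yl]-4,4,5,5-tetramethyl-1,3,2-dioxaborolane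
Product: 19 5-hydroxy-7-(methoxymethoxy)-3-[(2S)-4-(methoxymethoxy)-2-{2-[(triethylsilyl)oxy]propan-2-yl}-2,3-dihydro-1-benzofuran-5-yl]-6-(3-methylbut-2-en-1-yl)-4H-chromen-4-one
Conditions: Pd(dppf)Cl2 (5 mol %), K2CO3, 1,4-dioxane/H2O, 80 °C
Reagents that add atoms: none
Why: Suzuki–Miyaura coupling of the reactive 3-iodochromone with the aryl boronate builds the isoflavone C-3–C-1' bond, and the hydrogen-bonded 5-OH, the MOM and silyl ethers and the prenyl group should be tolerated.

Step 12
Reactants: 19 5-hydroxy-7-(methoxymethoxy)-3-[(2S)-4-(methoxymethoxy)-2-{2-[(triethylsilyl)oxy]propan-2-yl}-2,3-dihydro-1-benzofuran-5-yl]-6-(3-methylbut-2-en-1-yl)-4H-chromen-4-one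
Product: 20 5,7-dihydroxy-3-[(2S)-4-hydroxy-2-(2-hydroxypropan-2-yl)-2,3-dihydro-1-benzofuran-5-yl]-6-(3-methylbut-2-en-1-yl)-4H-chromen-4-one (CNP0381477.1)
Conditions: 3 M aq. HCl, MeOH/THF, 45 °C, stopped at full conversion
Reagents that add atoms: none
Why: Acid-catalysed acetal exchange of both aryl MOM ethers and solvolysis of the tertiary silyl ether, under mild acid and short time so that the prenyl group should not cyclise onto the neighbouring phenols and the ether stereocentre is not affected.

Compound list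
1 | 2-bromoresorcinol (2-bromobenzene-1,3-diol) | Oc1cccc(O)c1Br | starting material
2 | 2-bromo-3-(methoxymethoxy)phenol | COCOc1cccc(O)c1Br | intermediate
3 | ethyl (R)-lactate | C[C@@H](O)C(=O)OCC | starting material
4 | ethyl (2S)-2-[2-bromo-3-(methoxymethoxy)phenoxy]propanoate | C[C@H](Oc1cccc(OCOC)c1Br)C(=O)OCC | intermediate
5 | (3S)-3-[2-bromo-3-(methoxymethoxy)phenoxy]butan-2-one | C[C@H](Oc1cccc(OCOC)c1Br)C(C)=O | intermediate (not isolated)
6 | (3S)-3-[2-bromo-3-(methoxymethoxy)phenoxy]-2-methylbutan-2-ol | C[C@H](Oc1cccc(OCOC)c1Br)C(C)(C)O | intermediate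
7 | {[(3S)-3-[2-bromo-3-(methoxymethoxy)phenoxy]-2-methylbutan-2-yl]oxy}triethylsilane | C[C@H](Oc1cccc(OCOC)c1Br)C(C)(C)O[Si](CC)(CC)CC | intermediate
8 | triethyl({2-[(2S)-4-(methoxymethoxy)-2,3-dihydro-1-benzofuran-2-yl]propan-2-yl}oxy)silane | COCOc1cccc2c1C[C@@H](C(C)(C)O[Si](CC)(CC)CC)O2 | intermediate
9 | 5-lithio derivative of 8 | [Li]c1ccc2c(c1OCOC)C[C@@H](C(C)(C)O[Si](CC)(CC)CC)O2 | intermediate (not isolated)
10 | 2-[(2S)-4-(methoxymethoxy)-2-{2-[(triethylsilyl)oxy]propan-2-yl}-2,3-dihydro-1-benzofuran-5-yl]-4,4,5,5-tetramethyl-1,3,2-dioxaborolane | CC1(C)OB(OC1(C)C)c1ccc2c(c1OCOC)C[C@@H](C(C)(C)O[Si](CC)(CC)CC)O2 | intermediate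
11 | 2,4,6-trihydroxyacetophenone | CC(=O)c1c(O)cc(O)cc1O | starting material
12 | 1-[2,6-dihydroxy-4-(methoxymethoxy)phenyl]ethanone | CC(=O)c1c(O)cc(OCOC)cc1O | intermediate
13 | tert-butyl 2-methylbut-3-en-2-yl carbonate | C=CC(C)(C)OC(=O)OC(C)(C)C | starting material
14 | 1-[2-hydroxy-4-(methoxymethoxy)-6-(2-methylbut-3-en-2-yloxy)phenyl]ethanone | CC(=O)c1c(O)cc(OCOC)cc1OC(C)(C)C=C | intermediate
15 | (E)-3-(dimethylamino)-1-[2-hydroxy-4-(methoxymethoxy)-6-(2-methylbut-3-en-2-yloxy)phenyl]prop-2-en-1-one | CN(C)/C=C/C(=O)c1c(O)cc(OCOC)cc1OC(C)(C)C=C | intermediate (not isolated)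
16 | 3-iodo-7-(methoxymethoxy)-5-(2-methylbut-3-en-2-yloxy)-4H-chromen-4-one | O=c1c(I)coc2cc(OCOC)cc(OC(C)(C)C=C)c12 | intermediate
17 | 3-iodo-7-(methoxymethoxy)-6-(3-methylbut-2-en-1-yl)-6H-chromene-4,5-dione | O=C1C(CC=C(C)C)C(OCOC)=CC2=C1C(=O)C(I)=CO2 | intermediate (not isolated)
18 | 5-hydroxy-3-iodo-7-(methoxymethoxy)-6-(3-methylbut-2-en-1-yl)-4H-chromen-4-one | O=c1c(I)coc2cc(OCOC)c(CC=C(C)C)c(O)c12 | intermediate
19 | 5-hydroxy-7-(methoxymethoxy)-3-[(2S)-4-(methoxymethoxy)-2-{2-[(triethylsilyl)oxy]propan-2-yl}-2,3-dihydro-1-benzofuran-5-yl]-6-(3-methylbut-2-en-1-yl)-4H-chromen-4-one | CC(C)=CCc1c(OCOC)cc2occ(-c3ccc4c(c3OCOC)C[C@@H](C(C)(C)O[Si](CC)(CC)CC)O4)c(=O)c2c1O | intermediate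
20 | 5,7-dihydroxy-3-[(2S)-4-hydroxy-2-(2-hydroxypropan-2-yl)-2,3-dihydro-1-benzofuran-5-yl]-6-(3-methylbut-2-en-1-yl)-4H-chromen-4-one | CC(C)=CCc1c(O)cc2occ(-c3ccc4c(c3O)C[C@@H](C(C)(C)O)O4)c(=O)c2c1O | target

Total step count: 12. Longest linear sequence: 8 steps (steps 1–6, 11 and 12).

Steps most likely to fail

Step 5. Oxidative addition into the doubly ortho-substituted C–Br bond may be slow, and the palladacycle may be lost to β-hydride elimination or to hydrodebromination after C–H activation of the MOM methylene. The fallback forms the same aryl–CH2 bond by an anionic Parham-type cyclisation; it sets out from 2 and comes back at 8. Methyl (R)-glycidate is opened at C-3 with HCl to methyl (2S)-3-chloro-2-hydroxypropanoate F1. Mitsunobu reaction of F1 with 2 (PPh3, DIAD) should give, with inversion, methyl (2R)-2-[2-bromo-3-(methoxymethoxy)phenoxy]-3-chloropropanoate F2. MeMgBr with CeCl3 at −78 °C, chosen to suppress enolisation and loss of chloride, should give (3R)-3-[2-bromo-3-(methoxymethoxy)phenoxy]-4-chloro-2-methylbutan-2-ol F3. Et3SiCl and imidazole convert it into {[(3R)-3-[2-bromo-3-(methoxymethoxy)phenoxy]-4-chloro-2-methylbutan-2-yl]oxy}triethylsilane F4. n-BuLi in THF at −100 °C exchanges bromine for lithium, and on warming the aryllithium should displace the primary chloride (5-exo-tet) to give 8.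

Step 8. The π-allyl palladium complex may alkylate the electron-rich ring at carbon instead of oxygen, or the tertiary ether may isomerise to the linear prenyl ether, which would misdirect the Claisen step. The fallback sets out from 12 and comes back at 14. Copper-catalysed O-propargylation with 3-chloro-3-methylbut-1-yne (DBU, CuCl2 cat., MeCN, 0 °C) should give 1-[2-hydroxy-4-(methoxymethoxy)-6-(2-methylbut-3-yn-2-yloxy)phenyl]ethanone F5. Lindlar semihydrogenation (H2, Pd/CaCO3/Pb, quinoline, EtOAc, rt) then reduces the alkyne to the alkene of 14.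

Step 6. Lithiation may be misdirected to C-7 next to the ring oxygen or to the benzylic CH2, where it would lead to ring opening by β-elimination. The fallback replaces metalation by phenol-controlled electrophilic bromination; it sets out from 8 and comes back at 10. Aqueous HCl in MeOH removes both protecting groups to give (2S)-2-(2-hydroxypropan-2-yl)-2,3-dihydro-1-benzofuran-4-ol F6. NBS with catalytic iPr2NH in CH2Cl2 at 0 °C should brominate ortho to the phenol and give (2S)-5-bromo-2-(2-hydroxypropan-2-yl)-2,3-dihydro-1-benzofuran-4-ol F7. MOMCl and iPr2NEt protect the phenol as 2-[(2S)-5-bromo-4-(methoxymethoxy)-2,3-dihydro-1-benzofuran-2-yl]propan-2-ol F8. Et3SiCl and imidazole give ({2-[(2S)-5-bromo-4-(methoxymethoxy)-2,3-dihydro-1-benzofuran-2-yl]propan-2-yl}oxy)triethylsilane F9. Miyaura borylation (B2pin2, Pd(dppf)Cl2, KOAc, dioxane, 90 °C) then gives 10.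

Further compounds
F1 | step 5 | methyl (2S)-3-chloro-2-hydroxypropanoate | ClC[C@@H](O)C(=O)OC
F2 | step 5 | methyl (2R)-2-[2-bromo-3-(methoxymethoxy)phenoxy]-3-chloropropanoate | ClC[C@H](Oc1cccc(OCOC)c1Br)C(=O)OC
F3 | step 5 | (3R)-3-[2-bromo-3-(methoxymethoxy)phenoxy]-4-chloro-2-methylbutan-2-ol | ClC[C@H](Oc1cccc(OCOC)c1Br)C(C)(C)O
F4 | step 5 | {[(3R)-3-[2-bromo-3-(methoxymethoxy)phenoxy]-4-chloro-2-methylbutan-2-yl]oxy}triethylsilane | ClC[C@H](Oc1cccc(OCOC)c1Br)C(C)(C)O[Si](CC)(CC)CC
F5 | step 8 | 1-[2-hydroxy-4-(methoxymethoxy)-6-(2-methylbut-3-yn-2-yloxy)phenyl]ethanone | CC(=O)c1c(O)cc(OCOC)cc1OC(C)(C)C#C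
F6 | step 6 | (2S)-2-(2-hydroxypropan-2-yl)-2,3-dihydro-1-benzofuran-4-ol | Oc1cccc2c1C[C@@H](C(C)(C)O)O2
F7 | step 6 | (2S)-5-bromo-2-(2-hydroxypropan-2-yl)-2,3-dihydro-1-benzofuran-4-ol | Oc1c(Br)ccc2c1C[C@@H](C(C)(C)O)O2
F8 | step 6 | 2-[(2S)-5-bromo-4-(methoxymethoxy)-2,3-dihydro-1-benzofuran-2-yl]propan-2-ol | COCOc1c(Br)ccc2c1C[C@@H](C(C)(C)O)O2
F9 | step 6 | ({2-[(2S)-5-bromo-4-(methoxymethoxy)-2,3-dihydro-1-benzofuran-2-yl]propan-2-yl}oxy)triethylsilane | COCOc1c(Br)ccc2c1C[C@@H](C(C)(C)O[Si](CC)(CC)CC)O2
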